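A small charge of catalyst, 0.10 mM in the amber run, gives readings up to 120 min, and from them we ask how fast target forms and whether it survives. We count in fractions of substrate and other conformer together.

| flask | substrate | other conformer | catalyst | remark | time |
|---|---|---|---|---|---|
| amber | 0.034 M | 0.025 M | 0.10 mM | run made earlier |  |
| alpha | 0.050 M | 0.0250 M | 0.10 mM |  | 6.0 h |
| epsilon | 0.050 M | 0.0250 M | 0.20 mM |  | 6.0 h |
| eta | 0.050 M | 0.0250 M | 0.40 mM |  | 6.0 h |

amber run (percent of the substrate and other conformer together charged)

| time / min | target / % | substrate / % |
|---|---|---|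
| 20.0 | 3.0 | 82.4 |
| 40.0 | 6.3 | 83.7 |
| 50.0 | 8.7 | 81.5 |
| 80.0 | 14.0 | 79.0 |
| 90.0 | 14.7 | 77.1 |
| 120 | 18.1 | 72.1 |

(scatter of a reading: 1 percentage point)

- what was read earlier has a scatter of 1 percentage point, one standard deviation
- no earlier run changes the charge of catalyst; that part of a forecast is a guess
- "hardly changes" means that all values lie within two and a half points (for a concentration: within two and a half percent of the largest)

* [target] at the end for alpha, epsilon, eta, in this order
* the shape of the row from first to last (falls, then rises / hardly changes / rises all the way / rises, then falls / falls all the way)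

Substrate reads 83.7% at 40.0 min against 57.6% charged, so other conformer passes into substrate, and we let the whole charge feed target. At fixed catalyst we take the making as pseudo-first-order in substrate. Target reaches 8.7% at 50.0 min, which gives a making constant of 0.125 h⁻¹.

From 80.0 min to 120 min target climbs 0.0615 h⁻¹, with substrate near 75.6% and target near 16.1%. Making should give 0.0945 h⁻¹, more than that climb, so we read a loss of target of about 0.204 h⁻¹ of itself.

Putting this back, we let the early target suffer the same loss, which raises our making constant to 0.135 h⁻¹. The loss constant, the share of standing target that disappears per hour, then reads 0.254 h⁻¹. One standard deviation of the two readings moves it by 0.132 h⁻¹, so our ceiling, an estimate and not a strict bound, uses 0.122 h⁻¹ and our floor, likewise an estimate, 0.386 h⁻¹.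

We scale making with catalyst, which is a guess, and take target at 6.0 h as m/(d−m) times the difference of the two decays, e^(−mt) − e^(−dt).

| flask | making | ceiling | reckoned | floor |
|---|---|---|---|---|
| alpha | 0.135 h⁻¹ | 37.6% | 25.8% | 18.6% |
| epsilon | 0.271 h⁻¹ | 51.7% | 33.7% | 23.1% |
| eta | 0.541 h⁻¹ | 57.1% | 33.7% | 20.9% |

We commit to 0.0193 M, 0.0253 M and 0.0253 M: a rise, then level.

The forecast gives 0.034 M, 0.056 M, 0.07 M, rises all the way, saying “No reversibility or catalyst death is visible”, and each value lies above our ceiling.

The flask gives 0.0203 M, 0.0253 M, 0.0241 M: rises, then falls, with the turn at 0.25 mM of catalyst.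

    substrate ⇌ other conformer (K = 0.0250, k = 0.0952 h⁻¹)
    substrate + catalyst → catalyst + target (k = 1520 M⁻¹ h⁻¹)
    catalyst + other conformer → catalyst + isomer of the product (k = 1430 M⁻¹ h⁻¹)
    target → over-reaction product (k = 0.247 h⁻¹)

Over-reaction product stands at 30.3% in alpha at 6.00 h. With our constants, making over loss in alpha at that time is 0.775; the flask's value is 0.896. In eta at 3.00 h, our constants put loss at 0.127 h⁻¹ and making at 0.0857 h⁻¹, less than the loss, and eta's target goes from 49.9% to 32.2% at 6.00 h.

The numbers in the tables were computed with made-up constants; the scatter is artificial.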